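# Proposed synthesis of (2S,3S,4S,6R)-3,4,6-trihydroxy-6-[2-(oxazol-5-ylmethyl)oxazol-4-yl]hexan-2-yl hexadecanoate (23)

Chain numbering used throughout: C1 is the carbinol on ring A, C2 the CH2, C3 and C4 the carbinols, C5 the acyloxy carbon, C6 the methyl. Ring A is the 2,4-disubstituted oxazole; ring B is the oxazol-5-yl ring.

## Structural features

The target is a six-carbon chain attached at C1 to C4 of ring A. C2 of ring A is joined through one methylene to C5 of ring B, an oxazole with no other substituent. The chain has four stereocentres: the C1 carbinol (R) is 1,3-syn to the C3 carbinol (S) across the C2 methylene, and C3, C4 and C5 (all S) are contiguous, with C3/C4 anti and C4/C5 syn. Three oxygens are free hydroxyls; only the C5 oxygen, next to the C6 methyl, carries the hexadecanoyl ester. The ester sits beside the free C4 hydroxyl, so 1,2-acyl migration under base or strong acid is the main fragility. Other weak points are the heterobenzylic C1 carbinol, the acidic and oxidisable methylene between rings A and B, and the Lewis-basic ring nitrogens. The real difficulty is therefore not the bis-oxazole but telling four similar secondary oxygens apart, two of them in a syn 1,2-diol of which only one is acylated. The key step uses the C4–C5 pair: in a 2-alkoxy-3-oxobutanoate the future C4 lies between a ketone and an ester and is configurationally labile, so a single catalytic reduction of the C5 ketone can fix both centres and deliver C5–OH free with the C4 oxygen masked.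

## Logic of the disconnections

**23 ⇐ 22 ⇐ 21.** The last bonds cut are protecting-group bonds: the benzylic C–O bond on the C4 oxygen of 22 and, one step earlier, the two acetal C–O bonds that tie the C1 and C3 oxygens in 21. The C4 hydroxyl is the only one that can take the acyl group by 1,2-migration, so it is released last and under neutral conditions. The gain is that every oxygen of 23 other than C5–O is masked in 21 by groups that leave without base. The demand is that hydrogenolysis spares both oxazoles and the heterobenzylic C1–O bond, and that the acid used on the acetal does not move the ester to C3.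

**21 ⇐ 19 + 20.** The C5–O acyl bond is cut. In 19 the C5 hydroxyl is the only free nucleophile, so the C16 chain, which dominates mass and polarity, arrives late from 20. The demand is clean acylation of a hindered secondary alcohol flanked by C6 and the benzyloxy carbon.

**19 ⇐ 18 ⇐ 17.** The O–Si bond on C5 and the acetal are cut. The syn 1,3-diol of 17 is the natural site for a six-membered acetal with both substituents equatorial, and the silyl ether that has protected C5–O since the start is the only fluoride-labile group. The acetalisation must leave the silyl ether alone, and the fluoride step must not disturb the inter-ring methylene.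

**17 ⇐ 15.** The C1–H bond is cut. Tracing the C1 carbinol to a ketone lets the existing C3 hydroxyl direct hydride delivery (1,3-syn) without an external chiral reagent. The demand is that boron chelates C3–O and C1=O rather than the ring nitrogens.

**15 ⇐ 13 + 6.** The C2–C3 bond is cut; it is the only skeletal C–C bond made on the chain. The cut separates the achiral bis-oxazole 13 from the four-carbon 6 and creates C3 under the control of C4. The forward step must enolise only the acetyl group and add anti to the benzyloxy group, without chelation.

**6 ⇐ 5 ⇐ 4.** The oxidation level at C3 is changed (ester to aldehyde) and the O–Si bond at C5 is cut. In 4 the two oxygens are already differentiated; silylating the free one carries that differentiation through to 19. The demand is partial reduction without epimerising C4, which is again α to a carbonyl in 6.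

**4 ⇐ 3.** The C5–H bond is cut (key step). Both stereocentres of the C4/C5 pair are removed at once because C4 is labile in 3. The gain is a racemic keto ester made without any chiral reagent. The demand is racemisation faster than reduction, catalyst control of the ketone face, and a syn preference.

**3 ⇐ 2 ⇐ 1.** The C4–O bond to the benzyl ether oxygen and then the C4=N2 bond are cut, leading back to the commodity 1. The demand is that O–H insertion outruns Wolff rearrangement.

**13 ⇐ 12 ⇐ 11.** The C–CH3 bond of the acetyl group is cut. This leads to 11; single addition of the methyl nucleophile is secured by passing through 12.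

**11 ⇐ 9 ⇐ 7 + 8.** In ring A the O1–C5 bond and the C4=C5 unsaturation are cut, then the amide C–N bond. Ring A is built from 8 (N3, C4, C5 and the carboxyl carbon) and 7 (C2, the methylene and ring B, bought intact). The demand is cyclodehydration and dehydrogenation in the presence of the activated inter-ring CH2.

## Other disconnections considered

**Alternative 1:** The cut is the O1–C5 bond of ring A, made last. The forward key step would be a Robinson–Gabriel-type cyclodehydration of the 2-acylamino aldehyde A2 with PPh3, (BrCCl2)2 and 2,6-di-tert-butyl-4-methylpyridine, then DBU. It would give A1, the C1, C3, C4 tris(tert-butyldimethylsilyl) ether of 23 with the palmitate in place. The amino carbon of A2 would come from 8 by way of the N-Boc N,O-isopropylidene serinal A3. Felkin-controlled addition of a C2 nucleophile to A3 would place the C1 oxygen anti to nitrogen, which is the arrangement 23 needs, and the amino carbon is then consumed as C4 of ring A.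

- In its favour: ring A is absent during chain building, so no azole nitrogen competes for boron, aluminium or palladium reagents. On this point alternative 1 is the better plan.
- In its favour: C1 is set by a well-understood 1,2-induction from an inexpensive centre that leaves no trace. This is equal in principle to the 1,3-induction used in the chosen plan.
- Against: A2 is an aldehyde with a β-silyloxy group at C1, so in the DBU phase β-elimination of that group can compete with loss of HBr and would erase the centre that the serine carbon was meant to relay.
- Against: the ring closure is the last skeletal operation on the most valuable intermediate.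
- Against: three silyl ethers must then be removed beside the palmitate, with the C4 hydroxyl emerging next to the ester under fluoride, which invites acyl migration.
- Step economy: the chain must be grown linearly from A3 and followed by N-deprotection, acylation and oxidation, so the longest linear sequence should exceed that of the chosen plan. The chosen plan also ends with a neutral hydrogenolysis rather than a triple desilylation.

**Alternative 2:** The cut is the bond between C1 and C4 of ring A. The forward key step would be a Fukuyama coupling of the S-ethyl thioester A5 with the zinc reagent A7, made from the iodide A6, under PdCl2(PPh3)2, giving the ketone A4. The C3–C5 triad of A5 would be bought as 2-deoxy-L-fucose A8, whose cis-3,4-diol takes the acetonide and leaves the C5 oxygen for acylation.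

- In its favour: three of the four stereocentres come from the chiral pool with no stereoselective step. On stereochemical certainty for C3–C5 alternative 2 is better than the chosen plan.
- In its favour: the C5 oxygen is differentiated by the sugar's own geometry, the coupling tolerates ester and acetonide, and the plan is as convergent as the chosen one.
- Against: C1 is still a ketone in A4 and the C3 oxygen is locked in the acetonide. The hydroxyl-directed 1,3-syn reduction used in the chosen plan is therefore not available, and C1 would need reagent control. For a heteroaryl ketone that is realistic, so this is a moderate rather than a decisive objection.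
- Against: A4 has an alkoxy leaving group β to the ketone and can eliminate by an E1cB path under basic conditions.
- Against: A6 has the least accessible halogenation pattern of an oxazole, and zinc insertion must tolerate the acidic inter-ring methylene.
- Against: A8 is a costly starting material.
- Step economy: with A6 and A8 in hand the count would be equal or slightly lower than in the chosen plan. The risk moves to making A6 and to reducing A4.

**Alternative 3:** The cut is the C5–O ester bond together with the C5 stereocentre. The forward key step would be opening of the cis-4,5-epoxy alcohol A10 at C5, with inversion, by palmitic acid and Ti(OiPr)4. It would give A9, the C1 silyl ether of 23, and one desilylation would finish the synthesis.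

- In its favour: the ester bond, the C5 configuration and the free C4 hydroxyl arise in one step with no protecting group on C4 or C5, no benzyl ether and no hydrogenation. In protecting-group economy of the endgame alternative 3 is better than the chosen plan.
- Equal: both plans fix the C4/C5 pair in a single operation.
- Against: regioselection (C5 over C4) depends on titanium binding the C3 hydroxyl, and two oxazole nitrogens compete for the metal.
- Against: Ti(OiPr)4 also catalyses transesterification, so transfer of the acyl group to isopropoxide or to the C4 or C3 oxygen is a plausible drain.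
- Against: A10 needs the erythro relation between C3–OH and the epoxide. Hydroxyl-directed epoxidation of the Z-allylic alcohol A11 is expected to be biased toward threo by allylic 1,3-strain, so an inversion or a reagent-controlled epoxidation of a slow cis-olefin would be needed.
- Timing: the chosen plan sets the pair at the outset on a four-carbon compound, where failure costs little; alternative 3 does so at the end on the complete skeleton.
- Step economy: overall roughly equal once the preparation of A10 is counted.

Key step: step 3

Remarks on the chemistry (assumptions):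
- The sense of induction in step 3 is not assigned in advance. The enantiomer of the TsDPEN complex is selected to give 4, and nothing else changes with that choice.
- The benzyloxy carbon is 2R in 4 and becomes 4S in 23 only because the ranking of its two carbon neighbours is exchanged; the spatial arrangement is the same.
- Compound 8 is handled as its commercial hydrochloride.

## Route

Step 1
Reactants: 1 methyl acetoacetate
Product: 2 methyl 2-diazo-3-oxobutanoate
Conditions: p-ABSA, Et3N, MeCN, 0 °C → rt
Reagents that add atoms: 4-acetamidobenzenesulfonyl azide (p-ABSA), CC(=O)Nc1ccc(cc1)S(=O)(=O)N=[N+]=[N-]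
Why: Regitz diazo transfer to an active methylene compound; p-ABSA is chosen as a bench-stable sulfonyl azide and the acceptor-acceptor diazo product is among the more stable diazo compounds.

Step 2
Reactants: 2 methyl 2-diazo-3-oxobutanoate
Product: 3 methyl (±)-2-(benzyloxy)-3-oxobutanoate
Conditions: Rh2(OAc)4 (1 mol %), BnOH (1.5 equiv), CH2Cl2, 40 °C, slow addition of 2
Reagents that add atoms: benzyl alcohol, OCc1ccccc1
Why: Rhodium carbenoid O–H insertion; the electrophilic carbenoid is trapped by the alcohol faster than it rearranges, and the racemic, enolisable product is exactly what step 3 requires.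

Step 3
Reactants: 3 methyl (±)-2-(benzyloxy)-3-oxobutanoate
Product: 4 methyl (2R,3S)-2-(benzyloxy)-3-hydroxybutanoate
Conditions: RuCl(p-cymene)(TsDPEN) (1 mol %, whichever enantiomer leads to the 2R,3S product), HCO2H/NEt3 (5:2), CH2Cl2, 30 °C
Reagents that add atoms: none
Why: Formate converts the 16-electron ruthenium amide into the 18-electron ruthenium hydride amine, which passes H from Ru and H from N to the C5 ketone of 3 through a concerted six-membered outer-sphere transition state; the ester is not reduced. The closest known reaction type is asymmetric transfer hydrogenation with dynamic kinetic resolution of 2-alkoxy-3-oxo esters to syn 2-alkoxy-3-hydroxy esters. No ring closes. C5 (3S in 4) is set by the chiral diamine/arene pocket, which selects the ketone face. C4 (2R in 4) is set because, of the two rapidly interconverting enantiomers of 3, the one that can hold its C–OBn bond anti to the incoming hydride (polar Felkin–Anh arrangement, which corresponds to the syn product) should be reduced faster. The step needs enantioselection and syn diastereoselection, both resting on enol-mediated racemisation being faster than reduction, which the doubly activated C4–H and the NEt3 buffer secure. It also needs chemoselection for ketone over ester, which is inherent to this hydride. The product should emerge with C5–OH free and the C4 oxygen benzylated, i.e. already differentiated.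

Step 4
Reactants: 4 methyl (2R,3S)-2-(benzyloxy)-3-hydroxybutanoate
Product: 5 methyl (2R,3S)-2-(benzyloxy)-3-[(tert-butyldimethylsilyl)oxy]butanoate
Conditions: TBSCl, imidazole, DMF, rt
Reagents that add atoms: tert-butyldimethylsilyl chloride, CC(C)(C)[Si](C)(C)Cl
Why: Standard silylation of a secondary alcohol; imidazole is too weak a base to epimerise the ester α-carbon, and the silyl ether is the one fluoride-labile group of the route.

Step 5
Reactants: 5 methyl (2R,3S)-2-(benzyloxy)-3-[(tert-butyldimethylsilyl)oxy]butanoate
Product: 6 (2R,3S)-2-(benzyloxy)-3-[(tert-butyldimethylsilyl)oxy]butanal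
Conditions: iBu2AlH (1.1 equiv), CH2Cl2, −78 °C; MeOH, then aq. potassium sodium tartrate; used crude at once
Reagents that add atoms: none
Why: Partial reduction of an α-alkoxy ester; the tetrahedral aluminium hemiacetal is stabilised by the neighbouring benzyloxy oxygen at −78 °C and collapses to the aldehyde only on work-up, and immediate use limits epimerisation at C4.

Step 6
Reactants: 7 2-(oxazol-5-yl)acetic acid; 8 L-serine methyl ester
Product: 9 methyl (2S)-3-hydroxy-2-[2-(oxazol-5-yl)acetamido]propanoate
Conditions: EDC·HCl, HOBt, NMM, CH2Cl2, 0 °C → rt (8 as its hydrochloride)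
Reagents that add atoms: none
Why: Carbodiimide amide coupling through the HOBt active ester; the amine is acylated in preference to the primary hydroxyl, which needs no protection.

Step 7
Reactants: 9 methyl (2S)-3-hydroxy-2-[2-(oxazol-5-yl)acetamido]propanoate
Product: 11 methyl 2-(oxazol-5-ylmethyl)oxazole-4-carboxylate, via oxazoline 10 (not isolated)
Conditions: Deoxo-Fluor, CH2Cl2, −20 °C; then BrCCl3, DBU, 0 °C → rt
Reagents that add atoms: none
Why: Cyclodehydration of a β-hydroxy amide (the activated primary hydroxyl is displaced by the amide oxygen, 5-exo-tet) gives oxazoline 10, and bromination at the ester α-carbon followed by loss of HBr aromatises it to ring A; the serine stereocentre is intentionally destroyed.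

Step 8
Reactants: 11 methyl 2-(oxazol-5-ylmethyl)oxazole-4-carboxylate
Product: 12 N-methoxy-N-methyl-2-(oxazol-5-ylmethyl)oxazole-4-carboxamide
Conditions: AlMe3, MeNHOMe·HCl, CH2Cl2, 0 °C → rt
Reagents that add atoms: N,O-dimethylhydroxylamine hydrochloride, CNOC.Cl
Why: Aluminium amide aminolysis of an ester to the Weinreb amide; the Lewis-acidic, weakly basic reagent avoids deprotonation of the inter-ring methylene that a Grignard-derived amide base could cause.

Step 9
Reactants: 12 N-methoxy-N-methyl-2-(oxazol-5-ylmethyl)oxazole-4-carboxamide
Product: 13 1-[2-(oxazol-5-ylmethyl)oxazol-4-yl]ethan-1-one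
Conditions: MeMgBr, THF, −78 → 0 °C; aq. NH4Cl
Reagents that add atoms: methylmagnesium bromide, C[Mg]Br
Why: Weinreb ketone synthesis; the magnesium-chelated tetrahedral intermediate prevents a second addition, and addition at low temperature should be faster than deprotonation of the inter-ring CH2.

Step 10
Reactants: 13 1-[2-(oxazol-5-ylmethyl)oxazol-4-yl]ethan-1-one; 6 (2R,3S)-2-(benzyloxy)-3-[(tert-butyldimethylsilyl)oxy]butanal
Product: 15 (3S,4S,5S)-4-(benzyloxy)-5-[(tert-butyldimethylsilyl)oxy]-3-hydroxy-1-[2-(oxazol-5-ylmethyl)oxazol-4-yl]hexan-1-one, via boron enolate 14 (not isolated)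
Conditions: c-Hex2BCl, Et3N, Et2O, 0 °C; then 6, −78 → −20 °C; pH 7 buffer, MeOH, H2O2, 0 °C
Reagents that add atoms: none
Why: Boron-mediated methyl ketone aldol addition: soft enolisation gives boron enolate 14, which adds through a closed Zimmerman–Traxler transition state in which boron has no free site to chelate the benzyloxy group. The aldehyde therefore reacts in the Felkin–Anh/Cornforth arrangement and the new C3 hydroxyl should form anti to C4–OBn (3S).

Step 11
Reactants: 15 (3S,4S,5S)-4-(benzyloxy)-5-[(tert-butyldimethylsilyl)oxy]-3-hydroxy-1-[2-(oxazol-5-ylmethyl)oxazol-4-yl]hexan-1-one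
Product: 17 (1R,3S,4S,5S)-4-(benzyloxy)-5-[(tert-butyldimethylsilyl)oxy]-1-[2-(oxazol-5-ylmethyl)oxazol-4-yl]hexane-1,3-diol, via diethylboron chelate 16 (not isolated)
Conditions: Et2BOMe, THF/MeOH (4:1), −78 °C; NaBH4; then MeOH, repeated evaporation
Reagents that add atoms: none
Why: Narasaka–Prasad reduction: the C3 alkoxyborane chelates the C1 ketone in a six-membered half-chair and external hydride attacks axially, so C1 should form 1,3-syn to C3 (1R). Methanolysis returns Et2BOMe and frees the diol.

Step 12
Reactants: 17 (1R,3S,4S,5S)-4-(benzyloxy)-5-[(tert-butyldimethylsilyl)oxy]-1-[2-(oxazol-5-ylmethyl)oxazol-4-yl]hexane-1,3-diol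
Product: 18 4-[(4R,6S)-6-[(1S,2S)-1-(benzyloxy)-2-[(tert-butyldimethylsilyl)oxy]propyl]-2,2-dimethyl-1,3-dioxan-4-yl]-2-(oxazol-5-ylmethyl)oxazole
Conditions: 2,2-dimethoxypropane, PPTS (cat.), CH2Cl2, rt
Reagents that add atoms: 2,2-dimethoxypropane, COC(C)(C)OC
Why: Transacetalisation of a syn 1,3-diol gives a chair dioxane with both substituents equatorial; PPTS is mild enough to leave the secondary silyl ether intact.

Step 13
Reactants: 18 4-[(4R,6S)-6-[(1S,2S)-1-(benzyloxy)-2-[(tert-butyldimethylsilyl)oxy]propyl]-2,2-dimethyl-1,3-dioxan-4-yl]-2-(oxazol-5-ylmethyl)oxazole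
Product: 19 (2S,3R)-3-(benzyloxy)-3-[(4S,6R)-2,2-dimethyl-6-[2-(oxazol-5-ylmethyl)oxazol-4-yl]-1,3-dioxan-4-yl]propan-2-ol
Conditions: TBAF, THF, 0 °C → rt
Reagents that add atoms: none
Why: Fluoride cleavage of the only silyl ether; acetal, benzyl ether and oxazoles are inert to fluoride, and C5–OH becomes the single free hydroxyl.

Step 14
Reactants: 19 (2S,3R)-3-(benzyloxy)-3-[(4S,6R)-2,2-dimethyl-6-[2-(oxazol-5-ylmethyl)oxazol-4-yl]-1,3-dioxan-4-yl]propan-2-ol; 20 palmitoyl chloride
Product: 21 (2S,3R)-3-(benzyloxy)-3-[(4S,6R)-2,2-dimethyl-6-[2-(oxazol-5-ylmethyl)oxazol-4-yl]-1,3-dioxan-4-yl]propan-2-yl hexadecanoate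
Conditions: Et3N, DMAP (cat.), CH2Cl2, 0 °C → rt
Reagents that add atoms: none
Why: DMAP-catalysed acylation through the acylpyridinium ion, which is reactive enough for a hindered secondary alcohol; no other hydroxyl is free, so the C16 ester can only form on the C5 oxygen.

Step 15
Reactants: 21 (2S,3R)-3-(benzyloxy)-3-[(4S,6R)-2,2-dimethyl-6-[2-(oxazol-5-ylmethyl)oxazol-4-yl]-1,3-dioxan-4-yl]propan-2-yl hexadecanoate
Product: 22 (2S,3S,4S,6R)-3-(benzyloxy)-4,6-dihydroxy-6-[2-(oxazol-5-ylmethyl)oxazol-4-yl]hexan-2-yl hexadecanoate
Conditions: AcOH/H2O/THF (3:1:1), 40 °C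
Reagents that add atoms: none
Why: Mild acid hydrolysis of the isopropylidene acetal; the C4 oxygen is still benzylated, so 1,2-acyl migration is impossible at this stage and only the slower 1,3-shift to C3 has to be avoided.

Step 16
Reactants: 22 (2S,3S,4S,6R)-3-(benzyloxy)-4,6-dihydroxy-6-[2-(oxazol-5-ylmethyl)oxazol-4-yl]hexan-2-yl hexadecanoate
Product: 23 (2S,3S,4S,6R)-3,4,6-trihydroxy-6-[2-(oxazol-5-ylmethyl)oxazol-4-yl]hexan-2-yl hexadecanoate
Conditions: H2 (1 atm), Pd(OH)2/C, EtOAc, rt
Reagents that add atoms: none
Why: Hydrogenolysis of a benzyl ether under neutral conditions; oxazoles and the electron-poor heteroaryl carbinol at C1 are expected to resist, and the C4 hydroxyl is released last without acid or base, so the ester should stay on C5.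

## Compound list

1 | methyl acetoacetate | CC(=O)CC(=O)OC | starting material
2 | methyl 2-diazo-3-oxobutanoate | CC(=O)C(=[N+]=[N-])C(=O)OC | intermediate
3 | methyl (±)-2-(benzyloxy)-3-oxobutanoate | CC(=O)C(OCc1ccccc1)C(=O)OC | intermediate
4 | methyl (2R,3S)-2-(benzyloxy)-3-hydroxybutanoate | O[C@@H](C)[C@@H](OCc1ccccc1)C(=O)OC | intermediate
5 | methyl (2R,3S)-2-(benzyloxy)-3-[(tert-butyldimethylsilyl)oxy]butanoate | CC(C)(C)[Si](C)(C)O[C@@H](C)[C@@H](OCc1ccccc1)C(=O)OC | intermediate
6 | (2R,3S)-2-(benzyloxy)-3-[(tert-butyldimethylsilyl)oxy]butanal | CC(C)(C)[Si](C)(C)O[C@@H](C)[C@@H](OCc1ccccc1)C=O | intermediate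
7 | 2-(oxazol-5-yl)acetic acid | OC(=O)Cc1cnco1 | starting material
8 | L-serine methyl ester (handled as its hydrochloride) | COC(=O)[C@@H](N)CO | starting material
9 | methyl (2S)-3-hydroxy-2-[2-(oxazol-5-yl)acetamido]propanoate | COC(=O)[C@@H](NC(=O)Cc1cnco1)CO | intermediate
10 | methyl (4S)-2-(oxazol-5-ylmethyl)-4,5-dihydrooxazole-4-carboxylate (formed in the flask) | COC(=O)[C@@H]1COC(Cc2cnco2)=N1 | intermediate
11 | methyl 2-(oxazol-5-ylmethyl)oxazole-4-carboxylate | COC(=O)c1coc(Cc2cnco2)n1 | intermediate
12 | N-methoxy-N-methyl-2-(oxazol-5-ylmethyl)oxazole-4-carboxamide | CON(C)C(=O)c1coc(Cc2cnco2)n1 | intermediate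
13 | 1-[2-(oxazol-5-ylmethyl)oxazol-4-yl]ethan-1-one | CC(=O)c1coc(Cc2cnco2)n1 | intermediate
14 | dicyclohexylboron enolate of 13 (formed in the flask) | C=C(OB(C1CCCCC1)C1CCCCC1)c1coc(Cc2cnco2)n1 | intermediate
15 | (3S,4S,5S)-4-(benzyloxy)-5-[(tert-butyldimethylsilyl)oxy]-3-hydroxy-1-[2-(oxazol-5-ylmethyl)oxazol-4-yl]hexan-1-one | CC(C)(C)[Si](C)(C)O[C@@H](C)[C@@H](OCc1ccccc1)[C@@H](O)CC(=O)c1coc(Cc2cnco2)n1 | intermediate
16 | C3-O-diethylboryl derivative of 15, boron coordinated to the C1 ketone (formed in the flask) | CC(C)(C)[Si](C)(C)O[C@@H](C)[C@@H](OCc1ccccc1)[C@@H](OB(CC)CC)CC(=O)c1coc(Cc2cnco2)n1 | intermediate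
17 | (1R,3S,4S,5S)-4-(benzyloxy)-5-[(tert-butyldimethylsilyl)oxy]-1-[2-(oxazol-5-ylmethyl)oxazol-4-yl]hexane-1,3-diol | CC(C)(C)[Si](C)(C)O[C@@H](C)[C@@H](OCc1ccccc1)[C@@H](O)C[C@@H](O)c1coc(Cc2cnco2)n1 | intermediate
18 | 4-[(4R,6S)-6-[(1S,2S)-1-(benzyloxy)-2-[(tert-butyldimethylsilyl)oxy]propyl]-2,2-dimethyl-1,3-dioxan-4-yl]-2-(oxazol-5-ylmethyl)oxazole | CC(C)(C)[Si](C)(C)O[C@@H](C)[C@@H](OCc1ccccc1)[C@@H]1C[C@H](c2coc(Cc3cnco3)n2)OC(C)(C)O1 | intermediate
19 | (2S,3R)-3-(benzyloxy)-3-[(4S,6R)-2,2-dimethyl-6-[2-(oxazol-5-ylmethyl)oxazol-4-yl]-1,3-dioxan-4-yl]propan-2-ol | O[C@@H](C)[C@@H](OCc1ccccc1)[C@@H]1C[C@H](c2coc(Cc3cnco3)n2)OC(C)(C)O1 | intermediate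
20 | palmitoyl chloride (hexadecanoyl chloride) | CCCCCCCCCCCCCCCC(Cl)=O | starting material
21 | (2S,3R)-3-(benzyloxy)-3-[(4S,6R)-2,2-dimethyl-6-[2-(oxazol-5-ylmethyl)oxazol-4-yl]-1,3-dioxan-4-yl]propan-2-yl hexadecanoate | CCCCCCCCCCCCCCCC(=O)O[C@@H](C)[C@@H](OCc1ccccc1)[C@@H]1C[C@H](c2coc(Cc3cnco3)n2)OC(C)(C)O1 | intermediate
22 | (2S,3S,4S,6R)-3-(benzyloxy)-4,6-dihydroxy-6-[2-(oxazol-5-ylmethyl)oxazol-4-yl]hexan-2-yl hexadecanoate | CCCCCCCCCCCCCCCC(=O)O[C@@H](C)[C@@H](OCc1ccccc1)[C@@H](O)C[C@@H](O)c1coc(Cc2cnco2)n1 | intermediate
23 | (2S,3S,4S,6R)-3,4,6-trihydroxy-6-[2-(oxazol-5-ylmethyl)oxazol-4-yl]hexan-2-yl hexadecanoate | CCCCCCCCCCCCCCCC(=O)O[C@@H](C)[C@@H](O)[C@@H](O)C[C@@H](O)c1coc(Cc2cnco2)n1 | target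

## Step count and least certain steps

Total: 16 steps. Longest linear sequence: 12 steps (steps 1–5, then 10–16, from 1). The ring A branch (steps 6–9) has four steps before the union in step 10.

**Step 3 (key step).** Reduction may outrun racemisation, or the catalyst may discriminate only weakly between a methyl group and the ester-bearing carbon, which would lower enantio- or diastereoselection. Fallback: set out from 3 and return at 4 by a ketoreductase-catalysed dynamic reductive resolution (enzyme panel, NADP+, iPrOH as hydride source, pH 7 phosphate buffer, 30 °C). Stereocontrol then comes from an enzyme pocket instead of a ruthenium hydride, while the substrate still racemises through its enol. This fallback makes no new compound (F0).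

**Step 10.** Facial selectivity may be eroded, because in a closed transition state the syn-disposed β-silyloxy group can work against the α-benzyloxy control. The ring nitrogens may also sequester the boron chloride and leave enolisation incomplete, and 6 may epimerise at C4 before it reacts. Fallback: set out from 13, convert it with TMSOTf/Et3N into 2-(oxazol-5-ylmethyl)-4-[1-(trimethylsilyloxy)ethenyl]oxazole F1, and combine F1 with 6 under BF3·OEt2 in CH2Cl2 at −78 °C (Mukaiyama aldol), returning at 15. In the open transition state the polar Felkin–Anh preference of the α-benzyloxy group and the 1,3-anti preference of the β-oxygen should point to the same aldehyde face.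

**Step 11.** Chelation may be incomplete if the azole nitrogens compete for boron, giving poor 1,3-syn selectivity; retro-aldol cleavage of the β-hydroxy ketone is also possible. Fallback: set out from 15 and return at 17 by catalyst-controlled asymmetric transfer hydrogenation of the heteroaryl ketone with RuCl(p-cymene)[(R,R)-TsDPEN] and HCO2H/NEt3. The (R,R) complex is chosen by analogy with aryl methyl ketones to give the 1R carbinol, and substrate chelation is replaced by reagent control. No new compound is made (F0).

**Step 7.** The doubly activated inter-ring methylene may be halogenated by BrCCl3/DBU, or the activated serine hydroxyl may eliminate instead of cyclising. Fallback: set out from 7 and convert it with CDI and then aqueous NH3 into 2-(oxazol-5-yl)acetamide F2. Condensation of F2 with methyl bromopyruvate (NaHCO3, THF, 60 °C) gives methyl 4-hydroxy-2-(oxazol-5-ylmethyl)-4,5-dihydrooxazole-4-carboxylate F3, which is dehydrated with TFAA/2,6-lutidine to return at 11. This is a Hantzsch-type oxazole synthesis that needs no oxidant and no base strong enough to touch the methylene.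

**Step 16.** Hydrogenolysis may be slow if the azole nitrogens bind the catalyst, and long reaction times raise the chance of C1–O hydrogenolysis or acyl migration. Fallback: set out from 21 and return directly at 23, omitting 22, by treatment with BCl3 and pentamethylbenzene in CH2Cl2 at −78 °C followed by MeOH/H2O. The Lewis acid cleaves the benzyl ether (the benzyl cation is trapped by the arene) and the isopropylidene acetal in one operation without hydrogen and at a temperature at which the ester should not move. No new compound is made (F0).

## Further compounds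

F0 | step 3 | none | none
F1 | step 10 | 2-(oxazol-5-ylmethyl)-4-[1-(trimethylsilyloxy)ethenyl]oxazole | C=C(O[Si](C)(C)C)c1coc(Cc2cnco2)n1
F0 | step 11 | none | none
F2 | step 7 | 2-(oxazol-5-yl)acetamide | NC(=O)Cc1cnco1
F3 | step 7 | methyl 4-hydroxy-2-(oxazol-5-ylmethyl)-4,5-dihydrooxazole-4-carboxylate (racemic) | COC(=O)C1(O)COC(Cc2cnco2)=N1
F0 | step 16 | none | none
A1 | alternative 1 | C1, C3, C4 tris(tert-butyldimethylsilyl) ether of 23 | CCCCCCCCCCCCCCCC(=O)O[C@@H](C)[C@@H](O[Si](C)(C)C(C)(C)C)[C@@H](O[Si](C)(C)C(C)(C)C)C[C@@H](O[Si](C)(C)C(C)(C)C)c1coc(Cc2cnco2)n1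
A2 | alternative 1 | (2S,3R,4S,6R,7R)-3,4,6-tris[(tert-butyldimethylsilyl)oxy]-8-oxo-7-[2-(oxazol-5-yl)acetamido]octan-2-yl hexadecanoate | CCCCCCCCCCCCCCCC(=O)O[C@@H](C)[C@@H](O[Si](C)(C)C(C)(C)C)[C@@H](O[Si](C)(C)C(C)(C)C)C[C@@H](O[Si](C)(C)C(C)(C)C)[C@@H](NC(=O)Cc1cnco1)C=O
A3 | alternative 1 | tert-butyl (4S)-4-formyl-2,2-dimethyloxazolidine-3-carboxylate | CC(C)(C)OC(=O)N1[C@H](C=O)COC1(C)C
A4 | alternative 2 | C1 ketone of 23 with C3/C4 isopropylidene acetal and C5 palmitate | CCCCCCCCCCCCCCCC(=O)O[C@@H](C)[C@H]1OC(C)(C)O[C@H]1CC(=O)c1coc(Cc2cnco2)n1
A5 | alternative 2 | S-ethyl 2,6-dideoxy-5-O-hexadecanoyl-3,4-O-isopropylidene-L-lyxo-hexonothioate | CCCCCCCCCCCCCCCC(=O)O[C@@H](C)[C@H]1OC(C)(C)O[C@H]1CC(=O)SCC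
A6 | alternative 2 | 4-iodo-2-(oxazol-5-ylmethyl)oxazole | Ic1coc(Cc2cnco2)n1
A7 | alternative 2 | [2-(oxazol-5-ylmethyl)oxazol-4-yl]zinc iodide | I[Zn]c1coc(Cc2cnco2)n1
A8 | alternative 2 | 2-deoxy-L-fucose (2,6-dideoxy-L-lyxo-hexose, open-chain form) | O[C@@H](C)[C@@H](O)[C@@H](O)CC=O
A9 | alternative 3 | C1 tert-butyldimethylsilyl ether of 23 | CCCCCCCCCCCCCCCC(=O)O[C@@H](C)[C@@H](O)[C@@H](O)C[C@@H](O[Si](C)(C)C(C)(C)C)c1coc(Cc2cnco2)n1
A10 | alternative 3 | (1S,3R)-3-[(tert-butyldimethylsilyl)oxy]-1-[(2S,3R)-3-methyloxiran-2-yl]-3-[2-(oxazol-5-ylmethyl)oxazol-4-yl]propan-1-ol | C[C@H]1O[C@H]1[C@@H](O)C[C@@H](O[Si](C)(C)C(C)(C)C)c1coc(Cc2cnco2)n1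
A11 | alternative 3 | (1R,3S,4Z)-1-[(tert-butyldimethylsilyl)oxy]-1-[2-(oxazol-5-ylmethyl)oxazol-4-yl]hex-4-en-3-ol | C/C=C\[C@@H](O)C[C@@H](O[Si](C)(C)C(C)(C)C)c1coc(Cc2cnco2)n1
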